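**Retrosynthetic overview** (ring atoms C1–C14 numbered as in the SMILES: C1 and C14 carry OAc, C5 carries OH)
1. Target ⇐ macrocyclic 1,14-diol with C5 silyl ether (acetylation, then desilylation).
2. The only ring (14-membered) is closed last at C11–C12: Zr-catalysed carboalumination of a C10≡C11 alkyne, then Pd coupling with a (12Z)-iodoalkene made by alkoxide-directed anti-carbomagnesiation (iPrMgCl, CuI; I2) of the C14 propargylic alcohol.
3. C2=C3 (Z) ⇐ Wittig union of a D-tartrate-derived α-alkoxy methyl ketone (C1, C14) with a γ-silyloxy ylide (C5 from (S)-α-hydroxy-γ-butyrolactone).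
4. Key step: the C8–C9 bond and the 6E olefin ⇐ [3,3]-sigmatropic Claisen (Saucy–Marbet) rearrangement of a tertiary vinyl carbinol with 2-methoxypropene; its methyl ketone becomes the C10≡C11 alkyne.
5. Ring order: no ring is made before step 16; the macrocycle is the only ring formed.

Assumption: dimethyl 2,3-O-isopropylidene-D-tartrate (1) and (S)-α-hydroxy-γ-butyrolactone (6) are bought as the only sources of chirality; all other reagents are achiral and commercial.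

**Western fragment (C12–C2)**

Step 1
Reactants: 1 dimethyl (4S,5S)-2,2-dimethyl-1,3-dioxolane-4,5-dicarboxylate
Product: 2 (4S,5S)-N4,N5-dimethoxy-N4,N5,2,2-tetramethyl-1,3-dioxolane-4,5-dicarboxamide
Conditions: MeNH(OMe)·HCl, iPrMgCl, THF, −20 °C
Reagents that add atoms: N,O-dimethylhydroxylamine hydrochloride, Cl.CNOC
Why: Aminolysis of both esters by the magnesium amide of MeNH(OMe) gives the bis-Weinreb amide without touching the two tartrate stereocentres, which are locked in the trans-dioxolane.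

Step 2
Reactants: 2 (4S,5S)-N4,N5-dimethoxy-N4,N5,2,2-tetramethyl-1,3-dioxolane-4,5-dicarboxamide
Product: 3 (4S,5S)-5-formyl-N-methoxy-N,2,2-trimethyl-1,3-dioxolane-4-carboxamide
Conditions: iBu2AlH (1.05 equiv), THF, −78 °C; aq. KNaC4H4O6
Reagents that add atoms: none
Why: Weinreb amide reduction stops at the chelated tetrahedral aluminate, so one equivalent of hydride gives mainly the mono-aldehyde (unreacted 2 is recycled) and the trans-acetonide prevents epimerisation.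

Step 3
Reactants: 3 (4S,5S)-5-formyl-N-methoxy-N,2,2-trimethyl-1,3-dioxolane-4-carboxamide
Product: 4 (4S,5R)-5-ethynyl-N-methoxy-N,2,2-trimethyl-1,3-dioxolane-4-carboxamide
Conditions: dimethyl (1-diazo-2-oxopropyl)phosphonate, K2CO3, MeOH, 0 °C → rt
Reagents that add atoms: dimethyl (1-diazo-2-oxopropyl)phosphonate, COP(=O)(OC)C(=[N+]=[N-])C(C)=O
Why: Ohira–Bestmann (Seyferth–Gilbert) homologation turns the aldehyde into the terminal alkyne, adding C12, under conditions mild enough for the α-alkoxy centre (the descriptor changes only through CIP priorities).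

Step 4
Reactants: 4 (4S,5R)-5-ethynyl-N-methoxy-N,2,2-trimethyl-1,3-dioxolane-4-carboxamide
Product: 5 1-[(4S,5R)-5-ethynyl-2,2-dimethyl-1,3-dioxolan-4-yl]ethan-1-one
Conditions: MeMgBr (2.5 equiv), THF, 0 °C; aq. NH4Cl
Reagents that add atoms: methylmagnesium bromide, C[Mg]Br
Why: Weinreb ketone synthesis, in which the stable magnesium chelate prevents over-addition and delivers the C2 methyl ketone.

**Eastern fragment (C3–C11)**

Step 5
Reactants: 6 (3S)-3-hydroxyoxolan-2-one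
Product: 7 (3S)-3-[(tert-butyldiphenylsilyl)oxy]oxolan-2-one
Conditions: TBDPSCl, imidazole, DMF, rt
Reagents that add atoms: tert-butyl(chloro)diphenylsilane, CC(C)(C)[Si](Cl)(c1ccccc1)c1ccccc1
Why: Silylation of the bought C5 carbinol with a bulky group that resists the later acid, base and heat and does not migrate.

Step 6
Reactants: 7 (3S)-3-[(tert-butyldiphenylsilyl)oxy]oxolan-2-one
Product: 8 (3S)-3-[(tert-butyldiphenylsilyl)oxy]-5-hydroxypentan-2-one (in equilibrium with its cyclic hemiketal)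
Conditions: MeLi (1.05 equiv), THF, −78 °C; aq. NH4Cl
Reagents that add atoms: methyllithium, [Li]C
Why: Mono-addition of MeLi to the lactone, whose lithium hemiketalate does not collapse at −78 °C, installs the C6 methyl group.

Step 7
Reactants: 8 (3S)-3-[(tert-butyldiphenylsilyl)oxy]-5-hydroxypentan-2-one
Product: 9 (3S)-3-[(tert-butyldiphenylsilyl)oxy]-4-methylhex-5-ene-1,4-diol (both C4 epimers)
Conditions: CH2=CHMgBr (3 equiv), THF, −78 → 0 °C
Reagents that add atoms: vinylmagnesium bromide, C=C[Mg]Br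
Why: Grignard addition to the ketone (the hemiketal opens under the basic conditions) gives the tertiary vinyl carbinol, whose new centre is irrelevant because it becomes sp2 in step 8.

Step 8 (key step)
Reactants: 9 (3S)-3-[(tert-butyldiphenylsilyl)oxy]-4-methylhex-5-ene-1,4-diol
Product: 11 (5E,7S)-7-[(tert-butyldiphenylsilyl)oxy]-9-[(2-methoxypropan-2-yl)oxy]-6-methylnon-5-en-2-one, via allyl isopropenyl ether 10 (not isolated)
Conditions: 2-methoxypropene (10 equiv), PPTS (5 mol%), toluene, rt then 120 °C (sealed tube); Et3N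
Reagents that add atoms: 2-methoxypropene, COC(C)=C
Why: Saucy–Marbet Claisen rearrangement, in which the chair [3,3]-sigmatropic shift of the allyl isopropenyl ether forms the C8–C9 bond and, with the bulky silyloxyalkyl group pseudo-equatorial, the 6E olefin (expected about 8:1, minor isomer removed by chromatography), while excess reagent masks the primary alcohol as its acetal.

Step 9
Reactants: 11 (5E,7S)-7-[(tert-butyldiphenylsilyl)oxy]-9-[(2-methoxypropan-2-yl)oxy]-6-methylnon-5-en-2-one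
Product: 14 (3S,4E)-3-[(tert-butyldiphenylsilyl)oxy]-4-methyl-9-(trimethylsilyl)non-4-en-8-yn-1-ol, via enol phosphate 12 (not isolated), via acetal-protected silylalkyne 13 (not isolated)
Conditions: LiN(iPr)2 (1.1 equiv), THF, −78 °C; ClP(O)(OEt)2; LiN(iPr)2 (2.3 equiv), −78 °C → rt; Me3SiCl; then 0.5 M HCl, THF, 0 °C
Reagents that add atoms: chlorotrimethylsilane, C[Si](C)(C)Cl
Why: Negishi methyl ketone to alkyne conversion (kinetic enol phosphate, elimination, C-silylation of the lithium acetylide) makes the protected C10≡C11 alkyne, and the acidic work-up removes only the very labile acetal.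

Step 10
Reactants: 14 (3S,4E)-3-[(tert-butyldiphenylsilyl)oxy]-4-methyl-9-(trimethylsilyl)non-4-en-8-yn-1-ol
Product: 15 tert-butyl{[(3S,4E)-1-iodo-4-methyl-9-(trimethylsilyl)non-4-en-8-yn-3-yl]oxy}diphenylsilane
Conditions: I2, PPh3, imidazole, CH2Cl2, 0 °C
Reagents that add atoms: iodine, II
Why: Appel-type (Garegg–Samuelsson) iodination of the primary alcohol, with no stereocentre involved.

Step 11
Reactants: 15 tert-butyl{[(3S,4E)-1-iodo-4-methyl-9-(trimethylsilyl)non-4-en-8-yn-3-yl]oxy}diphenylsilane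
Product: 16 [(3S,4E)-3-[(tert-butyldiphenylsilyl)oxy]-4-methyl-9-(trimethylsilyl)non-4-en-8-yn-1-yl]triphenylphosphonium iodide
Conditions: PPh3, MeCN, 80 °C
Reagents that add atoms: triphenylphosphine, c1ccc(cc1)P(c1ccccc1)c1ccccc1
Why: SN2 quaternisation of the primary iodide gives the Wittig salt.

**Union and macrocycle**

Step 12
Reactants: 16 [(3S,4E)-3-[(tert-butyldiphenylsilyl)oxy]-4-methyl-9-(trimethylsilyl)non-4-en-8-yn-1-yl]triphenylphosphonium iodide; 5 1-[(4S,5R)-5-ethynyl-2,2-dimethyl-1,3-dioxolan-4-yl]ethan-1-one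
Product: 18 (4R,5R)-4-ethynyl-2,2-dimethyl-5-[(2Z,5S,6E)-5-[(tert-butyldiphenylsilyl)oxy]-6-methyl-11-(trimethylsilyl)undeca-2,6-dien-10-yn-2-yl]-1,3-dioxolane, via phosphorus ylide 17 (not isolated)
Conditions: KN(SiMe3)2, THF, −78 °C; then 5, −78 → 0 °C
Reagents that add atoms: none
Why: Wittig olefination of an α-alkoxy methyl ketone with a salt-free non-stabilised ylide (Still's Z-selective case) places the oxygenated carbon C1 cis to C4, giving the 2Z olefin, and the trans-dioxolane keeps C1 from epimerising.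

Step 13
Reactants: 18 (4R,5R)-4-ethynyl-2,2-dimethyl-5-[(2Z,5S,6E)-5-[(tert-butyldiphenylsilyl)oxy]-6-methyl-11-(trimethylsilyl)undeca-2,6-dien-10-yn-2-yl]-1,3-dioxolane
Product: 19 (3R,4R,5Z,8S,9E)-8-[(tert-butyldiphenylsilyl)oxy]-5,9-dimethyl-14-(trimethylsilyl)tetradeca-5,9-dien-1,13-diyne-3,4-diol
Conditions: CF3CO2H/H2O (9:1), CH2Cl2, 0 °C
Reagents that add atoms: none
Why: Acid hydrolysis of the acetonide frees the C1/C14 diol, while the TBDPS ether and the C-silyl alkyne are stable to brief aqueous acid.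

Step 14
Reactants: 19 (3R,4R,5Z,8S,9E)-8-[(tert-butyldiphenylsilyl)oxy]-5,9-dimethyl-14-(trimethylsilyl)tetradeca-5,9-dien-1,13-diyne-3,4-diol
Product: 21 (1Z,3R,4R,5Z,8S,9E)-8-[(tert-butyldiphenylsilyl)oxy]-1-iodo-5,9-dimethyl-2-(propan-2-yl)-14-(trimethylsilyl)tetradeca-1,5,9-trien-13-yne-3,4-diol, via alkenylmagnesium chelate 20 (not isolated)
Conditions: iPrMgCl (6 equiv), CuI (20 mol%), THF, −20 °C → rt; then I2, −78 → 0 °C
Reagents that add atoms: isopropylmagnesium chloride, CC(C)[Mg]Cl; iodine, II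
Why: Duboudin alkoxide-directed, CuI-catalysed anti-carbomagnesiation puts isopropyl on C13 and magnesium on C12 cis to the C14 oxygen (five-membered chelate), and iodinolysis with retention gives the 12Z iodoalkene; the silylated alkyne has no directing group and stays inert.

Step 15
Reactants: 21 (1Z,3R,4R,5Z,8S,9E)-8-[(tert-butyldiphenylsilyl)oxy]-1-iodo-5,9-dimethyl-2-(propan-2-yl)-14-(trimethylsilyl)tetradeca-1,5,9-trien-13-yne-3,4-diol
Product: 22 (1Z,3R,4R,5Z,8S,9E)-8-[(tert-butyldiphenylsilyl)oxy]-1-iodo-5,9-dimethyl-2-(propan-2-yl)tetradeca-1,5,9-trien-13-yne-3,4-diol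
Conditions: K2CO3 (0.3 equiv), MeOH, rt
Reagents that add atoms: none
Why: Methanolysis of the alkynyl C–Si bond frees the terminal alkyne without affecting the iodoalkene or the TBDPS ether.

Step 16
Reactants: 22 (1Z,3R,4R,5Z,8S,9E)-8-[(tert-butyldiphenylsilyl)oxy]-1-iodo-5,9-dimethyl-2-(propan-2-yl)tetradeca-1,5,9-trien-13-yne-3,4-diol
Product: 24 (1R,2Z,5S,6E,10E,12Z,14R)-5-[(tert-butyldiphenylsilyl)oxy]-2,6,10-trimethyl-13-(propan-2-yl)cyclotetradeca-2,6,10,12-tetraene-1,14-diol, via alkenylalane 23 (not isolated)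
Conditions: AlMe3 (5 equiv), Cp2ZrCl2 (25 mol%), CH2Cl2, 0 °C → rt; then THF (0.002 M), ZnCl2 (20 mol%), Pd(PPh3)4 (10 mol%), 45 °C
Reagents that add atoms: trimethylaluminium, C[Al](C)C
Why: Negishi zirconium-catalysed syn-carboalumination adds methyl to C10 and aluminium to C11 (10E), and zerovalent palladium then couples the alkenylalane with the iodoalkene with retention at both sp2 carbons (Negishi coupling), closing the 14-membered ring with the 10E,12Z diene.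

Step 17
Reactants: 24 (1R,2Z,5S,6E,10E,12Z,14R)-5-[(tert-butyldiphenylsilyl)oxy]-2,6,10-trimethyl-13-(propan-2-yl)cyclotetradeca-2,6,10,12-tetraene-1,14-diol
Product: 25 (1R,2Z,5S,6E,10E,12Z,14R)-5-[(tert-butyldiphenylsilyl)oxy]-2,6,10-trimethyl-13-(propan-2-yl)cyclotetradeca-2,6,10,12-tetraene-1,14-diyl diacetate
Conditions: Ac2O, pyridine, DMAP (cat.), CH2Cl2, rt
Reagents that add atoms: acetic anhydride, CC(=O)OC(C)=O
Why: DMAP-catalysed acylation of the two free secondary alcohols, with C5 still silylated so that only C1 and C14 are acetylated.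

Step 18
Reactants: 25 (1R,2Z,5S,6E,10E,12Z,14R)-5-[(tert-butyldiphenylsilyl)oxy]-2,6,10-trimethyl-13-(propan-2-yl)cyclotetradeca-2,6,10,12-tetraene-1,14-diyl diacetate
Product: 26 target
Conditions: Bu4NF, AcOH (1:1), THF, rt
Reagents that add atoms: none
Why: Buffered fluoride cleaves the silyl ether at C5 without acetate migration or elimination of the allylic acetates.

**Compound list**
1 | dimethyl (4S,5S)-2,2-dimethyl-1,3-dioxolane-4,5-dicarboxylate (dimethyl 2,3-O-isopropylidene-D-tartrate) | COC(=O)[C@H]1OC(C)(C)O[C@@H]1C(=O)OC | starting material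
2 | (4S,5S)-N4,N5-dimethoxy-N4,N5,2,2-tetramethyl-1,3-dioxolane-4,5-dicarboxamide | CON(C)C(=O)[C@H]1OC(C)(C)O[C@@H]1C(=O)N(C)OC | intermediate
3 | (4S,5S)-5-formyl-N-methoxy-N,2,2-trimethyl-1,3-dioxolane-4-carboxamide | CON(C)C(=O)[C@H]1OC(C)(C)O[C@@H]1C=O | intermediate
4 | (4S,5R)-5-ethynyl-N-methoxy-N,2,2-trimethyl-1,3-dioxolane-4-carboxamide | CON(C)C(=O)[C@H]1OC(C)(C)O[C@@H]1C#C | intermediate
5 | 1-[(4S,5R)-5-ethynyl-2,2-dimethyl-1,3-dioxolan-4-yl]ethan-1-one | CC(=O)[C@H]1OC(C)(C)O[C@@H]1C#C | intermediate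
6 | (3S)-3-hydroxyoxolan-2-one ((S)-α-hydroxy-γ-butyrolactone) | O[C@H]1CCOC1=O | starting material
7 | (3S)-3-[(tert-butyldiphenylsilyl)oxy]oxolan-2-one | CC(C)(C)[Si](c1ccccc1)(c1ccccc1)O[C@H]1CCOC1=O | intermediate
8 | (3S)-3-[(tert-butyldiphenylsilyl)oxy]-5-hydroxypentan-2-one | CC(=O)[C@H](CCO)O[Si](c1ccccc1)(c1ccccc1)C(C)(C)C | intermediate
9 | (3S)-3-[(tert-butyldiphenylsilyl)oxy]-4-methylhex-5-ene-1,4-diol (C4 epimers) | C=CC(C)(O)[C@H](CCO)O[Si](c1ccccc1)(c1ccccc1)C(C)(C)C | intermediate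
10 | tert-butyl{[(3S)-1-[(2-methoxypropan-2-yl)oxy]-4-methyl-4-(prop-1-en-2-yloxy)hex-5-en-3-yl]oxy}diphenylsilane (allyl isopropenyl ether) | C=CC(C)(OC(C)=C)[C@H](CCOC(C)(C)OC)O[Si](c1ccccc1)(c1ccccc1)C(C)(C)C | intermediate
11 | (5E,7S)-7-[(tert-butyldiphenylsilyl)oxy]-9-[(2-methoxypropan-2-yl)oxy]-6-methylnon-5-en-2-one | CC(=O)CC/C=C(\C)[C@H](CCOC(C)(C)OC)O[Si](c1ccccc1)(c1ccccc1)C(C)(C)C | intermediate
12 | diethyl (5E,7S)-7-[(tert-butyldiphenylsilyl)oxy]-9-[(2-methoxypropan-2-yl)oxy]-6-methylnona-1,5-dien-2-yl phosphate (enol phosphate) | C=C(OP(=O)(OCC)OCC)CC/C=C(\C)[C@H](CCOC(C)(C)OC)O[Si](c1ccccc1)(c1ccccc1)C(C)(C)C | intermediate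
13 | tert-butyl{[(3S,4E)-1-[(2-methoxypropan-2-yl)oxy]-4-methyl-9-(trimethylsilyl)non-4-en-8-yn-3-yl]oxy}diphenylsilane | C[Si](C)(C)C#CCC/C=C(\C)[C@H](CCOC(C)(C)OC)O[Si](c1ccccc1)(c1ccccc1)C(C)(C)C | intermediate
14 | (3S,4E)-3-[(tert-butyldiphenylsilyl)oxy]-4-methyl-9-(trimethylsilyl)non-4-en-8-yn-1-ol | C[Si](C)(C)C#CCC/C=C(\C)[C@H](CCO)O[Si](c1ccccc1)(c1ccccc1)C(C)(C)C | intermediate
15 | tert-butyl{[(3S,4E)-1-iodo-4-methyl-9-(trimethylsilyl)non-4-en-8-yn-3-yl]oxy}diphenylsilane | C[Si](C)(C)C#CCC/C=C(\C)[C@H](CCI)O[Si](c1ccccc1)(c1ccccc1)C(C)(C)C | intermediate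
16 | [(3S,4E)-3-[(tert-butyldiphenylsilyl)oxy]-4-methyl-9-(trimethylsilyl)non-4-en-8-yn-1-yl]triphenylphosphonium iodide | C[Si](C)(C)C#CCC/C=C(\C)[C@H](CC[P+](c1ccccc1)(c1ccccc1)c1ccccc1)O[Si](c1ccccc1)(c1ccccc1)C(C)(C)C.[I-] | intermediate
17 | [(3S,4E)-3-[(tert-butyldiphenylsilyl)oxy]-4-methyl-9-(trimethylsilyl)non-4-en-8-yn-1-ylidene]triphenyl-λ5-phosphane (ylide) | C[Si](C)(C)C#CCC/C=C(\C)[C@H](CC=P(c1ccccc1)(c1ccccc1)c1ccccc1)O[Si](c1ccccc1)(c1ccccc1)C(C)(C)C | intermediate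
18 | (4R,5R)-4-ethynyl-2,2-dimethyl-5-[(2Z,5S,6E)-5-[(tert-butyldiphenylsilyl)oxy]-6-methyl-11-(trimethylsilyl)undeca-2,6-dien-10-yn-2-yl]-1,3-dioxolane | C#C[C@H]1OC(C)(C)O[C@@H]1/C(C)=C\C[C@H](O[Si](c2ccccc2)(c2ccccc2)C(C)(C)C)/C(C)=C/CCC#C[Si](C)(C)C | intermediate
19 | (3R,4R,5Z,8S,9E)-8-[(tert-butyldiphenylsilyl)oxy]-5,9-dimethyl-14-(trimethylsilyl)tetradeca-5,9-dien-1,13-diyne-3,4-diol | C#C[C@@H](O)[C@H](O)/C(C)=C\C[C@H](O[Si](c1ccccc1)(c1ccccc1)C(C)(C)C)/C(C)=C/CCC#C[Si](C)(C)C | intermediate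
20 | (Z)-alkenylmagnesium chloride bis(chloromagnesium alkoxide) from 19 (Mg on C12 cis to the C14 oxygen, isopropyl on C13) | Cl[Mg]/C=C(/C(C)C)[C@@H](O[Mg]Cl)[C@H](O[Mg]Cl)/C(C)=C\C[C@H](O[Si](c1ccccc1)(c1ccccc1)C(C)(C)C)/C(C)=C/CCC#C[Si](C)(C)C | intermediate
21 | (1Z,3R,4R,5Z,8S,9E)-8-[(tert-butyldiphenylsilyl)oxy]-1-iodo-5,9-dimethyl-2-(propan-2-yl)-14-(trimethylsilyl)tetradeca-1,5,9-trien-13-yne-3,4-diol | I/C=C(/C(C)C)[C@@H](O)[C@H](O)/C(C)=C\C[C@H](O[Si](c1ccccc1)(c1ccccc1)C(C)(C)C)/C(C)=C/CCC#C[Si](C)(C)C | intermediate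
22 | (1Z,3R,4R,5Z,8S,9E)-8-[(tert-butyldiphenylsilyl)oxy]-1-iodo-5,9-dimethyl-2-(propan-2-yl)tetradeca-1,5,9-trien-13-yne-3,4-diol | I/C=C(/C(C)C)[C@@H](O)[C@H](O)/C(C)=C\C[C@H](O[Si](c1ccccc1)(c1ccccc1)C(C)(C)C)/C(C)=C/CCC#C | intermediate
23 | (E)-alkenyldimethylalane bis(dimethylaluminium alkoxide) from 22 (Me on C10, Al on C11) | I/C=C(/C(C)C)[C@@H](O[Al](C)C)[C@H](O[Al](C)C)/C(C)=C\C[C@H](O[Si](c1ccccc1)(c1ccccc1)C(C)(C)C)/C(C)=C/CC/C(C)=C/[Al](C)C | intermediate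
24 | (1R,2Z,5S,6E,10E,12Z,14R)-5-[(tert-butyldiphenylsilyl)oxy]-2,6,10-trimethyl-13-(propan-2-yl)cyclotetradeca-2,6,10,12-tetraene-1,14-diol | O[C@@H]1/C(C)=C\C[C@H](O[Si](c2ccccc2)(c2ccccc2)C(C)(C)C)/C(C)=C/CC/C(C)=C/C=C(/C(C)C)[C@H]1O | intermediate
25 | (1R,2Z,5S,6E,10E,12Z,14R)-5-[(tert-butyldiphenylsilyl)oxy]-2,6,10-trimethyl-13-(propan-2-yl)cyclotetradeca-2,6,10,12-tetraene-1,14-diyl diacetate | CC(=O)O[C@@H]1/C(C)=C\C[C@H](O[Si](c2ccccc2)(c2ccccc2)C(C)(C)C)/C(C)=C/CC/C(C)=C/C=C(/C(C)C)[C@H]1OC(C)=O | intermediate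
26 | (1R,2Z,5S,6E,10E,12Z,14R)-5-hydroxy-2,6,10-trimethyl-13-(propan-2-yl)cyclotetradeca-2,6,10,12-tetraene-1,14-diyl diacetate | CC(=O)O[C@@H]1/C(C)=C\C[C@H](O)/C(C)=C/CC/C(C)=C/C=C(/C(C)C)[C@H]1OC(C)=O | target

**Totals**
Total step count: 18. Longest linear sequence: 14 steps (6 → 26, steps 5–18).

**Three steps most likely to fail**

Step 8 (Claisen rearrangement of a tertiary carbinol: the E/Z ratio at C6=C7 rests only on the size difference between methyl and the silyloxyalkyl group, and the tertiary allylic alcohol may ionise). The fallback sets out from 7 and comes back at 14, building the 6E olefin by carbometalation instead. Lactone 7 is reduced with iBu2AlH (CH2Cl2, −78 °C) to the lactol (3S)-3-[(tert-butyldiphenylsilyl)oxy]oxolan-2-ol F1. Ohira–Bestmann homologation (K2CO3, MeOH) gives the alkynol (3S)-3-[(tert-butyldiphenylsilyl)oxy]pent-4-yn-1-ol F2. Zirconium-catalysed carboalumination (AlMe3, Cp2ZrCl2) with iodine quench gives the iodoalkene (3S,4E)-3-[(tert-butyldiphenylsilyl)oxy]-5-iodo-4-methylpent-4-en-1-ol F3. B-alkyl Suzuki–Miyaura coupling (Pd(dppf)Cl2, AsPh3, Cs2CO3, DMF/H2O, rt) of F3 with the borane 9-[4-(trimethylsilyl)but-3-yn-1-yl]-9-borabicyclo[3.3.1]nonane F4, made in the flask from 4-(trimethylsilyl)but-1-en-3-yne and 9-BBN-H, then gives 14.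

Step 14 (carbomagnesiation with a secondary Grignard reagent on a late, polyfunctional 1,2-diol). The fallback sets out from 2 and comes back at 21, making the C12=C13 bond by carbonyl olefination. Mono-addition of iPrMgCl (THF, 0 °C) to 2 gives the keto amide (4S,5S)-N-methoxy-N,2,2-trimethyl-5-(2-methylpropanoyl)-1,3-dioxolane-4-carboxamide F5. Stork–Zhao olefination with Ph3P=CHI (from (iodomethyl)triphenylphosphonium iodide and NaN(SiMe3)2, THF, −78 °C) should place iodine cis to the oxygenated carbon by the same α-alkoxy-ketone bias as in step 12, although that bias is less certain for an isopropyl ketone, so the isomers would be separated and the geometry checked by NOE. This gives the iodoalkene (4S,5R)-5-[(1Z)-1-iodo-3-methylbut-1-en-2-yl]-N-methoxy-N,2,2-trimethyl-1,3-dioxolane-4-carboxamide F6. MeMgBr converts F6 into the methyl ketone 1-[(4S,5R)-5-[(1Z)-1-iodo-3-methylbut-1-en-2-yl]-2,2-dimethyl-1,3-dioxolan-4-yl]ethan-1-one F7. Wittig reaction of F7 with ylide 17 gives the acetonide (4R,5R)-4-[(1Z)-1-iodo-3-methylbut-1-en-2-yl]-2,2-dimethyl-5-[(2Z,5S,6E)-5-[(tert-butyldiphenylsilyl)oxy]-6-methyl-11-(trimethylsilyl)undeca-2,6-dien-10-yn-2-yl]-1,3-dioxolane F8, and CF3CO2H/H2O hydrolysis gives 21.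

Step 16 (one-pot carboalumination and intramolecular alkenyl–alkenyl coupling to a 14-membered ring in the presence of aluminium alkoxides). The fallback sets out from 22 and comes back at 24, closing the ring by a tin-mediated coupling. Carboalumination (AlMe3, Cp2ZrCl2) of 22 is quenched with iodine to give the bis(iodoalkene) (1Z,3R,4R,5Z,8S,9E,13E)-8-[(tert-butyldiphenylsilyl)oxy]-1,14-diiodo-5,9,13-trimethyl-2-(propan-2-yl)tetradeca-1,5,9,13-tetraene-3,4-diol F9. Stille–Kelly cyclisation (Me3SnSnMe3, Pd(PPh3)4, dioxane, 90 °C, high dilution) then proceeds through the mono-stannane (1Z,3R,4R,5Z,8S,9E,13E)-8-[(tert-butyldiphenylsilyl)oxy]-1-iodo-5,9,13-trimethyl-2-(propan-2-yl)-14-(trimethylstannyl)tetradeca-1,5,9,13-tetraene-3,4-diol F10, whose intramolecular Stille coupling gives 24.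

**Further compounds**
F1 | step 8 | (3S)-3-[(tert-butyldiphenylsilyl)oxy]oxolan-2-ol | CC(C)(C)[Si](c1ccccc1)(c1ccccc1)O[C@H]1CCOC1O
F2 | step 8 | (3S)-3-[(tert-butyldiphenylsilyl)oxy]pent-4-yn-1-ol | C#C[C@H](CCO)O[Si](c1ccccc1)(c1ccccc1)C(C)(C)C
F3 | step 8 | (3S,4E)-3-[(tert-butyldiphenylsilyl)oxy]-5-iodo-4-methylpent-4-en-1-ol | I/C=C(\C)[C@H](CCO)O[Si](c1ccccc1)(c1ccccc1)C(C)(C)C
F4 | step 8 | 9-[4-(trimethylsilyl)but-3-yn-1-yl]-9-borabicyclo[3.3.1]nonane | C[Si](C)(C)C#CCCB1C2CCCC1CCC2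
F5 | step 14 | (4S,5S)-N-methoxy-N,2,2-trimethyl-5-(2-methylpropanoyl)-1,3-dioxolane-4-carboxamide | CC(C)C(=O)[C@H]1OC(C)(C)O[C@@H]1C(=O)N(C)OC
F6 | step 14 | (4S,5R)-5-[(1Z)-1-iodo-3-methylbut-1-en-2-yl]-N-methoxy-N,2,2-trimethyl-1,3-dioxolane-4-carboxamide | I/C=C(/C(C)C)[C@H]1OC(C)(C)O[C@@H]1C(=O)N(C)OC
F7 | step 14 | 1-[(4S,5R)-5-[(1Z)-1-iodo-3-methylbut-1-en-2-yl]-2,2-dimethyl-1,3-dioxolan-4-yl]ethan-1-one | I/C=C(/C(C)C)[C@H]1OC(C)(C)O[C@@H]1C(C)=O
F8 | step 14 | (4R,5R)-4-[(1Z)-1-iodo-3-methylbut-1-en-2-yl]-2,2-dimethyl-5-[(2Z,5S,6E)-5-[(tert-butyldiphenylsilyl)oxy]-6-methyl-11-(trimethylsilyl)undeca-2,6-dien-10-yn-2-yl]-1,3-dioxolane | I/C=C(/C(C)C)[C@H]1OC(C)(C)O[C@@H]1/C(C)=C\C[C@H](O[Si](c2ccccc2)(c2ccccc2)C(C)(C)C)/C(C)=C/CCC#C[Si](C)(C)C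
F9 | step 16 | (1Z,3R,4R,5Z,8S,9E,13E)-8-[(tert-butyldiphenylsilyl)oxy]-1,14-diiodo-5,9,13-trimethyl-2-(propan-2-yl)tetradeca-1,5,9,13-tetraene-3,4-diol | I/C=C(/C(C)C)[C@@H](O)[C@H](O)/C(C)=C\C[C@H](O[Si](c1ccccc1)(c1ccccc1)C(C)(C)C)/C(C)=C/CC/C(C)=C/I
F10 | step 16 | (1Z,3R,4R,5Z,8S,9E,13E)-8-[(tert-butyldiphenylsilyl)oxy]-1-iodo-5,9,13-trimethyl-2-(propan-2-yl)-14-(trimethylstannyl)tetradeca-1,5,9,13-tetraene-3,4-diol | I/C=C(/C(C)C)[C@@H](O)[C@H](O)/C(C)=C\C[C@H](O[Si](c1ccccc1)(c1ccccc1)C(C)(C)C)/C(C)=C/CC/C(C)=C/[Sn](C)(C)C
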